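The target is opened at C3=C4 of ring A, and the C4–C5 and C1–C10 bonds are then traced back to the ring-B alkene of cis-piperitol (eudesmane numbering; ring A: C1–C5, C10; ring B: C5–C10). The feature used is that O6 shares a face of ring B with the C4–C5 bond and the C10 methyl, while C1 lies opposite. A (1-bromovinyl)dimethylsilyl group on O6 therefore passes C4 to C5 by radical 5-exo closure, and the tertiary C10 radical takes an allyl group from allyltributylstannane on the far face. One operation sets C5 and quaternary C10; the precursor is simply the bromovinylsilyl ether of cis-piperitol.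

Key step: step 4

Assumption: (S)-piperitone (1) is taken to be purchasable in high enantiomeric purity, since it supplies the C7 configuration from which C6, C5 and C10 are relayed.

Step 1
Reactants: 1 (S)-piperitone, (6S)-3-methyl-6-(propan-2-yl)cyclohex-2-en-1-one
Product: 2 cis-piperitol, (1R,6S)-3-methyl-6-(propan-2-yl)cyclohex-2-en-1-ol
Conditions: LiBH(s-Bu)3, THF, −78 °C; then aq NaOH, H2O2, 0 °C
Reagents that add atoms: none
Why: Bulky trialkylborohydride 1,2-reduction of a β-substituted enone, in which hydride should arrive on the carbonyl face away from the adjacent isopropyl group and so set C6 with the hydroxyl cis to isopropyl without a separation of epimers, the β-methyl group suppressing conjugate reduction.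

Step 2
Reactants: 3 chlorodimethylvinylsilane
Product: 5 (1-bromoethenyl)chlorodimethylsilane, via chloro(1,2-dibromoethyl)dimethylsilane 4 (not isolated)
Conditions: Br2, CH2Cl2, −78 → 0 °C; evaporate; then Et3N, hexane, reflux; filter under N2, distil
Reagents that add atoms: bromine BrBr
Why: Bromination–dehydrobromination of a vinylsilane (bromine addition, then amine-induced E2 loss of HBr through the acidified α-silyl C–H), the standard entry to 1-bromovinylsilanes, with a tertiary amine chosen so that the Si–Cl bond is left alone.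

Step 3
Reactants: 2 cis-piperitol; 5 (1-bromoethenyl)chlorodimethylsilane
Product: 6 (1-bromoethenyl)dimethyl{[(1R,6S)-3-methyl-6-(propan-2-yl)cyclohex-2-en-1-yl]oxy}silane
Conditions: Et3N, DMAP (cat.), CH2Cl2, 0 °C → rt; filter through Et3N-deactivated silica, use at once
Reagents that add atoms: none
Why: Amine-mediated O-silylation of a secondary allylic alcohol with a chlorosilane, which touches no stereocenter and leaves the labile silyl ether free of protic material for the radical step.

Step 4
Reactants: 6 (1-bromoethenyl)dimethylsilyl ether of cis-piperitol; 7 allyltributylstannane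
Product: 8 cis-fused oxasilolane, 2,2,4-trimethyl-3-methylidene-7-(propan-2-yl)-4-(prop-2-en-1-yl)octahydro-2,1-benzoxasilole, with O1, C3, the C4 methyl and the isopropyl group on one face of the cyclohexane and the C4 allyl group on the other
Conditions: 7 (5 equiv), AIBN (0.2 equiv, in portions), PhH (0.2 M in 6), 80 °C; evaporate, take on crude
Reagents that add atoms: none
Why: Proposed new method: a stannyl radical from the AIBN-started chain removes the vinylic bromine of 6, the α-silyl vinyl radical adds to C5, and the tertiary C10 radical attacks 7 in an SH2′ step that releases the chain-carrying Bu3Sn radical. The closest known chemistry is the tin-hydride cyclisation of (1-bromovinyl)silyl ethers of allylic alcohols and, separately, cyclisation–allyl-transfer tandems of halides with 7; combining them to build a quaternary carbon is the untested part. The only ring formed is the temporary oxasilolane, by 5-exo-trig closure onto the less substituted alkene carbon, which should be preferred to 6-endo attack at the methyl-bearing C10. C5 is set by the tether, because the O–Si–C chain can reach C5 only on the O6 face (cis fusion). C10 is set by the bicycle, because with isopropyl equatorial the O6–Si bond is axial and 1,3-syn to one lobe of the C10 radical, so 7 should approach from the other face and place C1 trans to C4 and the methyl cis to O6. The step needs ring closure before any capture of the vinyl radical, and allyl transfer before a homoallyl–cyclopropylcarbinyl shift of the C10 radical; this should be secured by the fast 5-exo closure of vinyl radicals, a stannane concentration of about 1 M, the absence of a hydride source, and the fact that the shift would exchange a tertiary for a secondary radical.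

Step 5
Reactants: 8 cis-fused oxasilolane
Product: 9 1-[(1S,2R,3S,6S)-2-hydroxy-6-methyl-3-(propan-2-yl)-6-(prop-2-en-1-yl)cyclohexyl]ethan-1-one
Conditions: KF, KHCO3, 30% H2O2, THF/MeOH, rt → 40 °C
Reagents that add atoms: hydrogen peroxide OO
Why: Tamao oxidation, in which fluoride-activated peroxide oxidises the alkenyl C–Si bond to an enol that tautomerises to the C4 methyl ketone while the Si–O6 bond is hydrolysed to the free hydroxyl; C5 should hold because its acetyl group is already equatorial, the more stable epimer.

Step 6
Reactants: 9 hydroxy ketone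
Product: 10 1-[(1S,2R,3S,6S)-2-{[tert-butyl(dimethyl)silyl]oxy}-6-methyl-3-(propan-2-yl)-6-(prop-2-en-1-yl)cyclohexyl]ethan-1-one
Conditions: TBSOTf, 2,6-lutidine, CH2Cl2, −78 → 0 °C
Reagents that add atoms: tert-butyldimethylsilyl trifluoromethanesulfonate CC(C)(C)[Si](C)(C)OS(=O)(=O)C(F)(F)F
Why: Silyl triflate/lutidine O-silylation, the usual protection of hindered β-hydroxy ketones, which blocks retro-aldol cleavage and oxidation at O6 in the following steps.

Step 7
Reactants: 10 silyl ether
Product: 12 1-[2-{[tert-butyl(dimethyl)silyl]oxy}-6-(3-hydroxypropyl)-6-methyl-3-(propan-2-yl)cyclohexyl]ethan-1-one with the ring configuration of 10, via catechol boronate ester 11 (not isolated)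
Conditions: catecholborane, RhCl(PPh3)3 (2 mol %), THF, 0 °C → rt; then aq NaOH, H2O2, 0 °C
Reagents that add atoms: hydrogen peroxide OO
Why: Rhodium-catalysed hydroboration with catecholborane, which is known to take a terminal alkene in preference to a ketone and to place boron on the terminal carbon (C3), followed by peroxide oxidation of the C–B bond to the primary alcohol; no stereocenter is formed.

Step 8
Reactants: 12 primary alcohol
Product: 13 3-[2-acetyl-3-{[tert-butyl(dimethyl)silyl]oxy}-1-methyl-4-(propan-2-yl)cyclohexyl]propanal with the ring configuration of 10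
Conditions: Dess–Martin periodinane, NaHCO3, CH2Cl2, rt; use without storage
Reagents that add atoms: none
Why: Dess–Martin oxidation of a primary alcohol to the aldehyde under buffered conditions that leave the ketone, the silyl ether and C5 alone.

Step 9
Reactants: 13 keto aldehyde
Product: 14 tert-butyl{[(1R,2S,4aR,8aR)-4a,8-dimethyl-2-(propan-2-yl)-1,2,3,4,4a,5,6,8a-octahydronaphthalen-1-yl]oxy}dimethylsilane
Conditions: TiCl3(DME)1.5, Zn–Cu couple, DME, reflux; 13 added over 30 h by syringe pump
Reagents that add atoms: none
Why: Intramolecular McMurry coupling of a keto aldehyde, in which low-valent titanium joins C3 to C4 as a titanium pinacolate and deoxygenates it to the C3=C4 alkene; ring A closes across trans-diequatorial C5 and C10 substituents, so the trans fusion is inherited and no stereocenter is formed.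

Step 10
Reactants: 14 decalin silyl ether
Product: 15 (1R,2S,4aR,8aR)-4a,8-dimethyl-2-(propan-2-yl)-1,2,3,4,4a,5,6,8a-octahydronaphthalen-1-ol
Conditions: Bu4NF, THF, 50 °C
Reagents that add atoms: none
Why: Fluoride cleavage of a silyl ether, with nothing else in 14 able to react with fluoride.

Step 11
Reactants: 16 p-coumaric acid, (2E)-3-(4-hydroxyphenyl)prop-2-enoic acid
Product: 18 (2E)-3-(4-{[tert-butyl(dimethyl)silyl]oxy}phenyl)prop-2-enoic acid, via bis-silylated coumarate 17 (not isolated)
Conditions: TBSCl (2.5 equiv), imidazole, DMF, rt; then AcOH, THF/H2O, rt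
Reagents that add atoms: tert-butyldimethylsilyl chloride CC(C)(C)[Si](C)(C)Cl
Why: Exhaustive silylation of acid and phenol followed by selective hydrolysis of the far more labile silyl ester, which leaves the phenol masked so that it cannot compete as a nucleophile in the acylation.

Step 12
Reactants: 15 decalinol; 18 O-silyl p-coumaric acid
Product: 20 (1R,2S,4aR,8aR)-4a,8-dimethyl-2-(propan-2-yl)-1,2,3,4,4a,5,6,8a-octahydronaphthalen-1-yl (2E)-3-(4-{[tert-butyl(dimethyl)silyl]oxy}phenyl)prop-2-enoate, via mixed trichlorobenzoic anhydride 19 (not isolated)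
Conditions: 18, 2,4,6-Cl3C6H2COCl, Et3N, THF, rt; then 15, DMAP, PhMe, 80 °C
Reagents that add atoms: none
Why: Yamaguchi esterification, in which DMAP attacks the mixed anhydride at the unhindered cinnamoyl carbonyl and the acylpyridinium acylates the hindered axial O6 with retention at C6, the (E)-alkene being untouched.

Step 13
Reactants: 20 O-silyl ester
Product: 21 target, (1R,2S,4aR,8aR)-4a,8-dimethyl-2-(propan-2-yl)-1,2,3,4,4a,5,6,8a-octahydronaphthalen-1-yl (2E)-3-(4-hydroxyphenyl)prop-2-enoate
Conditions: Bu4NF, AcOH, THF, 0 °C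
Reagents that add atoms: none
Why: Buffered fluoride desilylation of an aryl silyl ether, which should be much faster than any attack on the hindered cinnamate, so the ester and the (E)-alkene are kept.

Compound list
1 | (S)-piperitone, (6S)-3-methyl-6-(propan-2-yl)cyclohex-2-en-1-one | CC1=CC(=O)[C@H](C(C)C)CC1 | starting material
2 | cis-piperitol, (1R,6S)-3-methyl-6-(propan-2-yl)cyclohex-2-en-1-ol | CC1=C[C@H](O)[C@H](C(C)C)CC1 | intermediate
3 | chlorodimethylvinylsilane | C=C[Si](C)(C)Cl | starting material
4 | chloro(1,2-dibromoethyl)dimethylsilane | C[Si](C)(Cl)C(Br)CBr | intermediate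
5 | (1-bromoethenyl)chlorodimethylsilane | C=C(Br)[Si](C)(C)Cl | intermediate
6 | (1-bromoethenyl)dimethylsilyl ether of cis-piperitol | CC1=C[C@H](O[Si](C)(C)C(Br)=C)[C@H](C(C)C)CC1 | intermediate
7 | allyltributylstannane | C=CC[Sn](CCCC)(CCCC)CCCC | starting material
8 | cis-fused oxasilolane with C4 methylidene on C5 and allyl plus methyl on C10 | C=C1[Si](C)(C)O[C@@H]2[C@H](C(C)C)CC[C@@](C)(CC=C)[C@H]12 | intermediate
9 | 1-[(1S,2R,3S,6S)-2-hydroxy-6-methyl-3-(propan-2-yl)-6-(prop-2-en-1-yl)cyclohexyl]ethan-1-one | O[C@@H]1[C@H](C(C)C)CC[C@@](C)(CC=C)[C@@H]1C(C)=O | intermediate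
10 | O6 tert-butyldimethylsilyl ether of 9 | CC(C)(C)[Si](C)(C)O[C@@H]1[C@H](C(C)C)CC[C@@](C)(CC=C)[C@@H]1C(C)=O | intermediate
11 | catechol boronate ester of 10 (boron on C3) | CC(C)(C)[Si](C)(C)O[C@@H]1[C@H](C(C)C)CC[C@@](C)(CCCB2Oc3ccccc3O2)[C@@H]1C(C)=O | intermediate
12 | C3 primary alcohol (3-hydroxypropyl on C10) | CC(C)(C)[Si](C)(C)O[C@@H]1[C@H](C(C)C)CC[C@@](C)(CCCO)[C@@H]1C(C)=O | intermediate
13 | keto aldehyde (C3 aldehyde, C4 methyl ketone) | CC(C)(C)[Si](C)(C)O[C@@H]1[C@H](C(C)C)CC[C@@](C)(CCC=O)[C@@H]1C(C)=O | intermediate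
14 | O6 tert-butyldimethylsilyl ether of the decalinol | CC1=CCC[C@]2(C)CC[C@@H](C(C)C)[C@@H](O[Si](C)(C)C(C)(C)C)[C@@H]12 | intermediate
15 | (1R,2S,4aR,8aR)-4a,8-dimethyl-2-(propan-2-yl)-1,2,3,4,4a,5,6,8a-octahydronaphthalen-1-ol | CC1=CCC[C@]2(C)CC[C@@H](C(C)C)[C@@H](O)[C@@H]12 | intermediate
16 | p-coumaric acid | OC(=O)/C=C/c1ccc(O)cc1 | starting material
17 | tert-butyldimethylsilyl (2E)-3-(4-{[tert-butyl(dimethyl)silyl]oxy}phenyl)prop-2-enoate | CC(C)(C)[Si](C)(C)OC(=O)/C=C/c1ccc(O[Si](C)(C)C(C)(C)C)cc1 | intermediate
18 | (2E)-3-(4-{[tert-butyl(dimethyl)silyl]oxy}phenyl)prop-2-enoic acid | OC(=O)/C=C/c1ccc(O[Si](C)(C)C(C)(C)C)cc1 | intermediate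
19 | mixed anhydride of 18 with 2,4,6-trichlorobenzoic acid | CC(C)(C)[Si](C)(C)Oc1ccc(/C=C/C(=O)OC(=O)c2c(Cl)cc(Cl)cc2Cl)cc1 | intermediate
20 | phenol O-silyl ether of the target | CC1=CCC[C@]2(C)CC[C@@H](C(C)C)[C@@H](OC(=O)/C=C/c3ccc(O[Si](C)(C)C(C)(C)C)cc3)[C@@H]12 | intermediate
21 | target, CNP0220414.1 | CC1=CCC[C@]2(C)CC[C@@H](C(C)C)[C@@H](OC(=O)/C=C/c3ccc(O)cc3)[C@@H]12 | target

Total step count: 13. Longest linear sequence: 11 steps (steps 1, 3, 4, 5, 6, 7, 8, 9, 10, 12, 13).

Steps most likely to fail

Step 4. The vinyl radical may be captured by the stannane before it closes, and the slowly trapped C10 radical may drift into the ring-expanded isomer through the cyclopropylcarbinyl shift. Allyl transfer may also show poor facial selectivity at C10. The fallback forms the same two bonds by known polar reactions, sets out from 1 and returns at 10. Compound 1 would be α-iodinated (I2, pyridine, CH2Cl2) to (6S)-2-iodo-3-methyl-6-(propan-2-yl)cyclohex-2-en-1-one F1. Reduction with LiBH(s-Bu)3 (THF, −78 °C) would give (1R,6S)-2-iodo-3-methyl-6-(propan-2-yl)cyclohex-2-en-1-ol F2, and silylation (TBSCl, imidazole, DMF) its tert-butyldimethylsilyl ether F3. Iodine–lithium exchange (t-BuLi, Et2O, −78 °C) and acylation with N-methoxy-N-methylacetamide would give 1-[(5S,6R)-6-{[tert-butyl(dimethyl)silyl]oxy}-2-methyl-5-(propan-2-yl)cyclohex-1-en-1-yl]ethan-1-one F4, which holds the C4–C5 bond. Hosomi–Sakurai conjugate allylation (allyltrimethylsilane, TiCl4, CH2Cl2, −78 °C) would then form the C1–C10 bond. The allyl group is expected to enter anti to the pseudoaxial silyloxy group, and protonation at C5 should give the equatorial acetyl epimer, which is 10.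

Step 9. Intermolecular pinacol coupling, aldol closure of the keto aldehyde or loss of the silyl ether on Lewis-acidic titanium may outrun ring closure. The fallback sets out from 13 and returns at 14. Double Wittig methylenation (Ph3PCH3Br, KOt-Bu, THF, 0 °C → reflux) would give the diene tert-butyl{[(1R,2S,3R,6S)-3-(but-3-en-1-yl)-3-methyl-2-(prop-1-en-2-yl)-6-(propan-2-yl)cyclohexyl]oxy}dimethylsilane F5. Ring-closing metathesis with second-generation Grubbs catalyst (H2IMes)(PCy3)Cl2Ru=CHPh (CH2Cl2, 40 °C) would then close the C3=C4 alkene with loss of ethene and give 14.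

Step 12. Acylation of the axial O6, which is flanked by the C7 isopropyl group and 1,3-diaxial to the C10 methyl, may be too slow, so that the activated acid decays first. The fallback builds the cinnamate on the oxygen instead of delivering it whole; it sets out from 15 and returns at 21 without phenol protection. Heating 15 with Meldrum's acid (PhMe, 110 °C) would give the malonic half ester 3-{[(1R,2S,4aR,8aR)-4a,8-dimethyl-2-(propan-2-yl)-1,2,3,4,4a,5,6,8a-octahydronaphthalen-1-yl]oxy}-3-oxopropanoic acid F6. Knoevenagel–Doebner condensation with 4-hydroxybenzaldehyde (pyridine, piperidine cat., 90 °C) would then give the (E)-p-coumarate 21 with loss of carbon dioxide.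

Further compounds
F1 | step 4 | (6S)-2-iodo-3-methyl-6-(propan-2-yl)cyclohex-2-en-1-one | CC1=C(I)C(=O)[C@H](C(C)C)CC1
F2 | step 4 | (1R,6S)-2-iodo-3-methyl-6-(propan-2-yl)cyclohex-2-en-1-ol | CC1=C(I)[C@H](O)[C@H](C(C)C)CC1
F3 | step 4 | tert-butyl{[(1R,6S)-2-iodo-3-methyl-6-(propan-2-yl)cyclohex-2-en-1-yl]oxy}dimethylsilane | CC1=C(I)[C@H](O[Si](C)(C)C(C)(C)C)[C@H](C(C)C)CC1
F4 | step 4 | 1-[(5S,6R)-6-{[tert-butyl(dimethyl)silyl]oxy}-2-methyl-5-(propan-2-yl)cyclohex-1-en-1-yl]ethan-1-one | CC1=C(C(C)=O)[C@H](O[Si](C)(C)C(C)(C)C)[C@H](C(C)C)CC1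
F5 | step 9 | tert-butyl{[(1R,2S,3R,6S)-3-(but-3-en-1-yl)-3-methyl-2-(prop-1-en-2-yl)-6-(propan-2-yl)cyclohexyl]oxy}dimethylsilane | CC(C)(C)[Si](C)(C)O[C@@H]1[C@H](C(C)C)CC[C@@](C)(CCC=C)[C@@H]1C(C)=C
F6 | step 12 | malonic half ester of 15 | CC1=CCC[C@]2(C)CC[C@@H](C(C)C)[C@@H](OC(=O)CC(O)=O)[C@@H]12
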